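I start from amounts. The charges, the earlier runs and the questions are these:

the same everywhere: precatalyst 2.5 mol%

|  | substrate | reagent | remark | time |
|---|---|---|---|---|
| Thursday's | 0.59 M | 0.50 equiv | run made earlier |  |
| Wednesday's | 0.83 M | 0.50 equiv | run made earlier |  |
| Tuesday's | 1.3 M | 0.50 equiv | run made earlier |  |
| theta | 0.59 M | 0.500 equiv | one stirred flow tank at steady state, fed with the mixture as stated, mean residence time 6.0 min |  |
| zeta | 0.59 M | 0.500 equiv | everything together in a closed stirred flask, run for 6.0 min | 6.0 min |
| epsilon | 0.59 M (fed, over 3.00 min) | 0.500 equiv | a stirred flask in which substrate is dosed at a steady rate over 3.00 min without added volume, worked up at 6.0 min | 6.0 min |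
| beta | 0.59 M | 0.500 equiv (fed, over 3.00 min) | all but reagent at the start; reagent goes in evenly over 3.00 min, the run ends at 6.0 min | 6.0 min |

- Thursday's (time / min: target / %): 0.500: 4; 1.50: 30; 3.00: 49; 4.00: 51; 6.00: 52
- Wednesday's (time / min: target / %): 0.500: 7; 1.00: 19; 2.00: 43; 4.00: 50; 8.00: 51
- Tuesday's (time / min: target / %): 1.33: 35; 3.00: 50; 4.00: 53; 6.00: 53; 8.00: 50

(each reading ± 1.5 percentage points)

- the stated concentrations are those of everything mixed, before any reaction; amounts are the same in each set-up
- the feed brings no volume worth counting
- the earlier runs were made in a closed, stirred flask

1. the set-up with the highest amount of target at the outlet or at the end, in percent of the substrate put in ("none" if the first two lie within 2 percentage points) (theta / zeta / epsilon / beta / none)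
2. amount of target at the outlet or at the end, in percent of the substrate put in, theta
3. amount of target at the outlet or at the end, in percent of the substrate put in, zeta
4. amount of target at the outlet or at the end, in percent of the substrate put in, epsilon
5. amount of target at the outlet or at the end, in percent of the substrate put in, beta

If one reagent makes one target, then 0.500 equiv of reagent, the limiting reagent, puts a ceiling at 50.0 % of the substrate charged. The readings reach that number a second way, with no stoichiometry in it: the last readings of the earlier runs stand at 52 %, 51 % and 50 %, with a scatter of 1.5 percentage points. The two ways agree, so I trust the late end of the curve.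

The early end is a straight rise. Thursday's run, at the concentration of the new flasks, climbs by a fraction 0.260 min⁻¹ of the charge, after a lag of 0.346 min, both read from scattered readings. Joining the ends gives the corner time, the moment when the straight rise meets the ceiling: 2.27 min.

Closed flask zeta runs for 6.0 min, longer than the corner time, so I put it at the ceiling. In epsilon and beta the feed ends at 3.00 min, and the 3.00 min that remain are longer than the corner time, so I put both at the ceiling too. These tie, so I say none.

In tank theta my two ways part. The straight rise times the mean residence time, equal to 6.0 min, gives 156 %, far above the ceiling. The straight rise is the one that cheats, since a tank works at its outlet composition, and Thursday's run near the ceiling climbs by only 0.0200 min⁻¹, as a reading. The tank needs 0.0833 min⁻¹, about a third of the straight rise, so I expect theta below the ceiling, without a firm figure.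

The forecast gives 46 % for theta, 51 % for zeta, 50 % for epsilon, 50.5 % for beta, and best none; the tank, it says, “runs at low residual reagent, where the rate falls off”.

    reagent + catalyst intermediate A ⇌ catalyst intermediate B (K = 6.80 M⁻¹, k = 6.80 M⁻¹ s⁻¹)
    catalyst intermediate B → free catalyst + target (k = 2.50 s⁻¹)
    substrate + free catalyst → catalyst intermediate A (k = 38.0 M⁻¹ s⁻¹)
    precatalyst → free catalyst (k = 0.00530 s⁻¹)

The flasks give 47.1 % for theta, 50.0 % for zeta, 50.0 % for epsilon and 50.0 % for beta, so best is none. Zeta stands at the ceiling, and its reagent counts as out at 2.99 min, later than the corner time. A second flask with 0.120 equiv of reagent has a ceiling of 12.0 % and a corner time of 0.808 min; it gives 12.0 %. The target in zeta has stopped rising, with 0 % of its reagent left at 6.00 min. At 60.0 min zeta holds 50.0 % of target, a change of 7.0 × 10⁻⁵ points. The catalyst in zeta is still moving, though: from 6.00 min to 60.0 min precatalyst goes from 14.8 % to 0 % of the catalyst charged, and catalyst intermediate A goes from 85.2 % to 100 %.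

(All runs were computed on assumed constants; noise was put on by code.)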